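Assumption: the SMILES encodes the (R)-configured ester (shikonin series), and every intermediate is drawn to deliver that configuration.

## Retrosynthetic overview

1. Ester C–O bond: target ⇒ shikonin + isobutyric acid (side-chain OH only; the peri-phenols are chelated).
2. Naphthazarin ⇒ 5,8-bis(MOM)-1,4-naphthoquinone ⇒ 2-substituted 5,8-bis(MOM)-1-naphthol (oxidation at the free C4).
3. Key disconnection, C2–C3 of the naphthol: intramolecular aldol condensation of an aryl ketone α-CH2 onto an ortho arylacetaldehyde, masked as its dimethyl acetal.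
4. Aryl ketone ⇒ aryllithium (5 steps from hydroquinone) + (R)-β-silyloxy Weinreb amide (5 steps from ethyl 4-chloroacetoacetate; stereocentre from asymmetric hydrogenation).
5. Ring order: the benzenoid ring comes from hydroquinone; the second ring is the only one formed (aldol), then oxidised to the quinone.

## Route

### Fragment A (aryl bromide)

**Step 1**
- Reactants: 1, hydroquinone
- Product: 2, 1,4-bis(methoxymethoxy)benzene
- Conditions: NaH, MOMCl, DMF, 0 °C → rt
- Reagents that add atoms: chloromethyl methyl ether, COCCl
- Why: Williamson-type O-alkylation of both phenoxides; MOM is stable to the organolithium steps and is a strong ortho-director.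

**Step 2**
- Reactants: 2
- Product: 3, 2-bromo-1,4-bis(methoxymethoxy)benzene
- Conditions: n-BuLi (1.1 equiv), THF, 0 °C; then BrCCl2CCl2Br, −78 °C → rt
- Reagents that add atoms: 1,2-dibromotetrachloroethane, BrC(Cl)(Cl)C(Cl)(Cl)Br
- Why: OMOM-directed ortho-metalation and electrophilic bromination; all four ring positions are equivalent, so one monobromide forms.

**Step 3**
- Reactants: 3
- Product: 4, 2-bromo-3,6-bis(methoxymethoxy)benzaldehyde
- Conditions: LDA (1.1 equiv), THF, −78 °C; then DMF, −78 → 0 °C; aq NH4Cl
- Reagents that add atoms: N,N-dimethylformamide, CN(C)C=O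
- Why: directed ortho-lithiation at the most acidic C–H (flanked by Br and OMOM) and formylation; kept at −78 °C to avoid aryne formation.

**Step 4**
- Reactants: 4
- Product: 5, 2-bromo-1,4-bis(methoxymethoxy)-3-(2-methoxyvinyl)benzene (E/Z mixture, inconsequential)
- Conditions: Ph3P(Cl)CH2OMe, KOt-Bu, THF, 0 °C → rt
- Reagents that add atoms: (methoxymethyl)triphenylphosphonium chloride, COC[P+](c1ccccc1)(c1ccccc1)c1ccccc1.[Cl-]
- Why: Wittig one-carbon homologation of the aldehyde to the enol ether; aryl bromide and MOM ethers are inert to the ylide.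

**Step 5**
- Reactants: 5
- Product: 6, 2-bromo-3-(2,2-dimethoxyethyl)-1,4-bis(methoxymethoxy)benzene
- Conditions: PPTS (5 mol%), dry MeOH, rt
- Reagents that add atoms: methanol, CO
- Why: acid-catalysed addition of MeOH to the enol ether (via the oxocarbenium ion) gives a single, organolithium-stable arylacetaldehyde acetal; PPTS at rt does not cleave aryl MOM ethers.

### Fragment B (chiral Weinreb amide)

**Step 6**
- Reactants: 7, ethyl 4-chloro-3-oxobutanoate
- Product: 8, ethyl (S)-4-chloro-3-hydroxybutanoate
- Conditions: H2 (100 atm), RuCl2[(R)-BINAP] (0.1 mol%), EtOH, 100 °C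
- Reagents that add atoms: none
- Why: Noyori asymmetric hydrogenation of the β-keto ester; (R)-BINAP–Ru delivers hydride to one face of the chelated ketone to give the (S)-chlorohydrin (about 97% ee), which is the only stereocentre-forming step of the route.

**Step 7**
- Reactants: 8
- Product: 9, ethyl (S)-3,4-epoxybutanoate (ethyl 2-[(2S)-oxiran-2-yl]acetate)
- Conditions: Ag2O, DME, 60 °C, dark
- Reagents that add atoms: none
- Why: silver-assisted intramolecular Williamson closure; the C3–O bond is not broken (retention), and the mild conditions avoid E1cB opening to the 4-hydroxycrotonate.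

**Step 8**
- Reactants: 9
- Product: 10, ethyl (R)-3-hydroxy-6-methylhept-5-enoate
- Conditions: Me2C=CHMgBr (1.5 equiv), CuI (10 mol%), THF, −40 → −20 °C
- Reagents that add atoms: 2-methyl-1-propenylmagnesium bromide, CC(C)=C[Mg]Br
- Why: copper-catalysed SN2 opening at the terminal epoxide carbon installs the prenyl terminus; the stereocentre is untouched (S → R is only a CIP priority change) and the ester survives at low temperature.

**Step 9**
- Reactants: 10
- Product: 11, (R)-3-hydroxy-N-methoxy-N,6-dimethylhept-5-enamide
- Conditions: MeNH(OMe)·HCl (3 equiv), i-PrMgCl (6 equiv), THF, −20 → 0 °C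
- Reagents that add atoms: N,O-dimethylhydroxylamine hydrochloride, CNOC.Cl
- Why: direct aminolysis of the ester by the magnesium amide (Weinreb amide formation); the β-alkoxide is not a leaving group under these conditions.

**Step 10**
- Reactants: 11
- Product: 12, (R)-3-(tert-butyldimethylsilyloxy)-N-methoxy-N,6-dimethylhept-5-enamide
- Conditions: TBSCl, imidazole, DMF, rt
- Reagents that add atoms: tert-butyldimethylsilyl chloride, CC(C)(C)[Si](C)(C)Cl
- Why: standard silylation of the secondary alcohol, which protects it for the organolithium coupling and the aldol step.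

### Fragment union and endgame

**Step 11**
- Reactants: 6 (1.2 equiv) and 12
- Product: 13, (3R)-3-(tert-butyldimethylsilyloxy)-1-[2-(2,2-dimethoxyethyl)-3,6-bis(methoxymethoxy)phenyl]-6-methylhept-5-en-1-one
- Conditions: 6, n-BuLi (1.2 equiv), THF, −78 °C, 15 min; then 12, −78 → −20 °C; aq NH4Cl
- Reagents that add atoms: none
- Why: Br/Li exchange followed by Weinreb ketone synthesis (the chelated tetrahedral intermediate stops over-addition); acetal, MOM, TBS and alkene are inert, and the stereocentre is β to the new carbonyl and untouched.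

**Step 12 (key ring closure)**
- Reactants: 13
- Product: 14, 2-[(1R)-1-(tert-butyldimethylsilyloxy)-4-methylpent-3-en-1-yl]-5,8-bis(methoxymethoxy)naphthalen-1-ol
- Conditions: (i) 10% aq oxalic acid on SiO2, CH2Cl2, rt; (ii) crude keto-aldehyde, piperidine/AcOH (0.3 equiv each), toluene, rt → 40 °C
- Reagents that add atoms: none
- Why: intramolecular aldol condensation (6-enolendo-exo-trig) of the ketone α-CH2 onto the unmasked arylacetaldehyde, driven by dehydration and tautomerisation to the aromatic naphthol; the carbinol carbon has no acidic hydrogen, so it keeps its (R) configuration, and the buffered amine conditions disfavour E1cB loss of the silyloxy group.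

**Step 13**
- Reactants: 14
- Product: 15, 2-[(1R)-1-(tert-butyldimethylsilyloxy)-4-methylpent-3-en-1-yl]-5,8-bis(methoxymethoxy)naphthalene-1,4-dione
- Conditions: Fremy's salt (2.5 equiv), aq KH2PO4, acetone/H2O, rt
- Reagents that add atoms: potassium nitrosodisulfonate, [K+].[K+].[O-]S(=O)(=O)N([O])S(=O)(=O)[O-]
- Why: Teuber oxidation of the 1-naphthol at its free para position (C2 is blocked) gives the 1,4-quinone; the near-neutral radical conditions spare the alkene, TBS and MOM groups.

**Step 14**
- Reactants: 15
- Product: 16, shikonin, 5,8-dihydroxy-2-[(1R)-1-hydroxy-4-methylpent-3-en-1-yl]naphthalene-1,4-dione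
- Conditions: AcCl in MeOH (about 0.5 M HCl), CH2Cl2, 0 °C → rt, quench with NaHCO3 at full conversion
- Reagents that add atoms: none
- Why: acid methanolysis removes the two chelation-activated peri-MOM ethers and the TBS ether in one operation; only O–CH2 and O–Si bonds break, so the stereocentre is retained, and low temperature with short contact time limits cycloshikonin formation.

**Step 15**
- Reactants: 16 and 17, isobutyric acid
- Product: 18, isobutylshikonin, (1R)-1-(5,8-dihydroxy-1,4-dioxo-1,4-dihydronaphthalen-2-yl)-4-methylpent-3-en-1-yl 2-methylpropanoate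
- Conditions: 17 (1.5 equiv), DCC (1.5 equiv), DMAP (0.2 equiv), CH2Cl2, 0 °C → rt
- Reagents that add atoms: isobutyric acid, CC(C)C(=O)O
- Why: Steglich esterification acylates only the side-chain alcohol, because the peri-phenols are hydrogen-bonded to the quinone carbonyls and poorly nucleophilic; acylation on oxygen retains the (R) configuration.

## Compound list

1 | hydroquinone | Oc1ccc(O)cc1 | starting material
2 | 1,4-bis(methoxymethoxy)benzene | COCOc1ccc(OCOC)cc1 | intermediate
3 | 2-bromo-1,4-bis(methoxymethoxy)benzene | COCOc1ccc(OCOC)c(Br)c1 | intermediate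
4 | 2-bromo-3,6-bis(methoxymethoxy)benzaldehyde | O=Cc1c(Br)c(OCOC)ccc1OCOC | intermediate
5 | 2-bromo-1,4-bis(methoxymethoxy)-3-(2-methoxyvinyl)benzene (E/Z) | COC=Cc1c(Br)c(OCOC)ccc1OCOC | intermediate
6 | 2-bromo-3-(2,2-dimethoxyethyl)-1,4-bis(methoxymethoxy)benzene | COC(OC)Cc1c(Br)c(OCOC)ccc1OCOC | intermediate
7 | ethyl 4-chloro-3-oxobutanoate | CCOC(=O)CC(=O)CCl | starting material
8 | ethyl (S)-4-chloro-3-hydroxybutanoate | CCOC(=O)C[C@H](O)CCl | intermediate
9 | ethyl (S)-3,4-epoxybutanoate | CCOC(=O)C[C@H]1CO1 | intermediate
10 | ethyl (R)-3-hydroxy-6-methylhept-5-enoate | CC(C)=CC[C@@H](O)CC(=O)OCC | intermediate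
11 | (R)-3-hydroxy-N-methoxy-N,6-dimethylhept-5-enamide | CC(C)=CC[C@@H](O)CC(=O)N(C)OC | intermediate
12 | (R)-3-(tert-butyldimethylsilyloxy)-N-methoxy-N,6-dimethylhept-5-enamide | CC(C)=CC[C@@H](O[Si](C)(C)C(C)(C)C)CC(=O)N(C)OC | intermediate
13 | (3R)-3-(TBSO)-1-[2-(2,2-dimethoxyethyl)-3,6-bis(methoxymethoxy)phenyl]-6-methylhept-5-en-1-one | CC(C)=CC[C@@H](O[Si](C)(C)C(C)(C)C)CC(=O)c1c(CC(OC)OC)c(OCOC)ccc1OCOC | intermediate
14 | 2-[(1R)-1-(TBSO)-4-methylpent-3-en-1-yl]-5,8-bis(methoxymethoxy)naphthalen-1-ol | CC(C)=CC[C@@H](O[Si](C)(C)C(C)(C)C)c1ccc2c(OCOC)ccc(OCOC)c2c1O | intermediate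
15 | 2-[(1R)-1-(TBSO)-4-methylpent-3-en-1-yl]-5,8-bis(methoxymethoxy)naphthalene-1,4-dione | CC(C)=CC[C@@H](O[Si](C)(C)C(C)(C)C)C1=CC(=O)c2c(OCOC)ccc(OCOC)c2C1=O | intermediate
16 | shikonin | CC(C)=CC[C@@H](O)C1=CC(=O)c2c(O)ccc(O)c2C1=O | intermediate
17 | isobutyric acid | CC(C)C(=O)O | starting material
18 | isobutylshikonin | CC(C)=CC[C@@H](OC(=O)C(C)C)C1=CC(=O)c2c(O)ccc(O)c2C1=O | target

## Step count and risks

- Total steps: 15.
- Longest linear sequence: 10 (steps 1–5 or 6–10, then 11–15).

Three steps most likely to fail:

1. **Step 12 (aldol ring closure).** The enolisable ketone carries a β-silyloxy group that can be lost by E1cB, and the free arylacetaldehyde can self-condense. Fallback: take the stereocentre out of the cyclisation. Close the ring on the side-chain-free methyl ketone (from lithiated 6 + N-methoxy-N-methylacetamide) to give 5,8-bis(MOM)-1-naphthol. Then ortho-formylate at C2 and build the side chain by Brown asymmetric allylation and cross-metathesis with 2-methyl-2-butene before the oxidation.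

2. **Step 14 (global acid deprotection).** Free shikonin can cyclise to cycloshikonin or solvolyse at the carbinol under acid. Fallback: change the endgame order so that the free carbinol never meets acid. Remove only the TBS group from 15 (HF·pyridine), esterify with isobutyryl chloride/pyridine, and cleave the peri-MOM ethers last from the ester (for example MgBr2·OEt2/EtSH); this costs one extra step.

3. **Step 11 (aryllithium + Weinreb amide).** The doubly ortho-substituted aryllithium may deprotonate the amide α-CH2 (recovered amide or β-elimination) instead of adding. Fallback: reduce 12 to the aldehyde (DIBAL-H), add the less basic arylcerium reagent (ArLi/CeCl3) to give the carbinol, and oxidise it to 13 with Dess–Martin periodinane.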